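# Proposed total synthesis of isospiculoic acid A

## Structural features

Isospiculoic acid A is a hydrindane: a cyclohexene (ring A: C1=C2, C3, C4, C5, C6) is fused through the C5–C6 bond to a cyclopentanone (ring B: C6, C7, C8, C9, C5), with an ethyl group on C1, the ketone at C8 and a methyl group on C9. Six stereocentres run in a chain C3–C4–C5–C6–C7 and on through the carbonyl to C9; C3 (ethyl, (E)-styryl) and C4 (ethyl, CO2H) are adjacent all-carbon quaternary centres, with both ethyl groups on one face (called α here) and styryl and carboxyl on the other (β). The ring fusion is trans (C5–H β, C6–H α), and the C7 ethyl (α) and the C9 methyl (β) are each trans to their ring neighbours, so ring B has the all-trans, thermodynamically preferred arrangement. Fragile points are the two enolisable centres C7 and C9 beside the ketone, the trisubstituted C1=C2 alkene and the styrene (sensitive to acid, hydrogenation and electrophiles), and a neopentyl carboxylic acid that resists acyl substitution. The real difficulty is the vicinal quaternary pair C3/C4 in absolute form and its relay to C5 and C6; C7 and C9 can be corrected by equilibration. The key step exploits the fact that ring B is a 2-methylcyclopentanone: C8, C9 and the methyl carbon can be held as a cyclopropanol, which arises from a C8 ester on the C6 side chain and a vinyl group on C5, so ring B closes through C8–C9 on a finished ring A.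

## Logic of the disconnections

25 ⇒ 24. No skeletal bond is cut; the C4 carboxyl O–H is replaced by an O–tert-butyl bond. The acid has to be masked through the organometallic steps by a group that nucleophiles cannot reach and that leaves without base. The forward step must cleave it by alkyl–oxygen fission without disturbing the alkenes or C7 and C9.

24 ⇒ 23. The C9 methyl carbon is reconnected to C8, folding the methyl ketone into a cyclopropanol. This hides the ketone and its two labile α-centres until the penultimate step. The forward opening must break the bond from C8 to the CH2 carbon (not C8–C9), and the base must settle C7 and C9 into the all-trans form.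

23 ⇒ 22. The bonds C8–C9 and C8–CH2 are cut; both start at the ester carbon and are made by one titanium reagent. Ring B disappears and a monocyclic ring A remains, with a vinyl group on C5 and an ester arm on C6 that are already trans. The forward step needs the terminal vinyl group to react in preference to the other two alkenes, and the methyl ester in preference to the tert-butyl ester.

22 ⇒ 20. The C7–ethyl bond is cut, leaving an acetate arm that traces to a bromoacetate. C7 is not a binding stereocentre here because it is equilibrated once C8 is a ketone. The enolate must be formed only after the anhydride of the earlier intermediates has gone, since next to an intact anhydride it would acylate itself on the C4 carbonyl through a five-membered ring.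

20 ⇒ 19 ⇒ 18 ⇒ 17. The tert-butyl C–O bond and the styryl C=C bond are cut, and the C3 formyl carbon of 18 is joined with the C4 carboxyl into the anhydride ring of 17. The two different quaternary substituents thereby become one symmetrical functional group, and the cis-diethylsuccinic anhydride is a Diels–Alder retron. The forward steps need reduction of only the C3 carbonyl, to the aldehyde oxidation level and no further, and an E-selective olefination.

17 ⇒ 16 ⇒ 14. The C1–ethyl bond is cut; the C1=C2 alkene becomes an enol triflate and then a C1 ketone. That ketone is what activates C5 and C6 in the preceding step. Enolisation must go toward C2, and the coupling must avoid β-hydride elimination and leave the anhydride alone.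

14 ⇒ 10 + 11 + 12. The C5–vinyl and C6–C7 bonds are cut at the β and α positions of an enone. Two stereocentres and two side chains are removed in one operation. The forward step relies on the cis-fused anhydride to direct the cuprate to the α face, and on alkylation of the resulting enolate anti to the new vinyl group.

10 ⇒ 8 + 3. The C2–C3 and C4–C5 bonds are cut ([4+2]). Both quaternary carbons then come from an achiral, symmetrical dienophile, cis by its geometry, and the absolute configuration comes from a removable amine. The demand is reactivity of a tetrasubstituted dienophile together with endo and facial control.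

8 ⇒ 6 ⇒ 4 + 5, and 3 ⇒ 1. The O–Si and C–N bonds of the diene and the two C–CO bonds of the anhydride are cut, which reaches commercial materials. The alkyne must be dicarboxylated cis.

## Other disconnections considered

Alternative 1: Diels–Alder construction of ring A. The cut is C2–C3 and C4–C5. The forward step is the [4+2] cycloaddition of the 1-amino-3-siloxybutadiene 8 with diethylmaleic anhydride 3; acid then hydrolyses the enol ether and expels the amine to give the cis-diethyl enone anhydride A1, which is the same compound as 10.
- In its favour: it is the only one of the four cuts that creates the vicinal quaternary carbons C3 and C4. It does so from a symmetrical dienophile whose geometry guarantees the cis relationship, and it leaves a C5=C6 enone ready for vicinal difunctionalisation.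
- Against it as the single strategic step: the dienophile is tetrasubstituted and therefore slow, the two anhydride carbonyls must be told apart later, and the step does nothing for ring B, the trans junction, C7 or C9.
- Comparison: on structure it is the better disconnection for ring A and the quaternary pair, to which the cyclopropanol closure contributes nothing. On mechanism a concerted suprafacial cycloaddition is at least the equal of the titanium chemistry in predictability. On step economy the two are not rivals: the chosen plan uses this cycloaddition as step 4 and adds the cyclopropanol closure for the part it cannot reach.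

Alternative 2: reductive Nazarov cyclisation. The cut is C5–C6 of ring B, with C1=C2 of ring A left for a later metathesis. In the forward step BF3·OEt2 activates the cross-conjugated (E,E)-dienone A3, a four-electron conrotatory closure forms C5–C6, and Et3SiH reduces the oxyallyl cation to the cyclopentanone A2. Ring-closing metathesis between the C1 methylidene and the C3 vinyl group (for instance with a second-generation Grubbs catalyst) would then give the methyl ester A4, and ester cleavage the target.
- In its favour: one step creates ring B with its ketone and sets C5 and C6 trans from the two E alkenes, leaving C7 and C9 to settle all-trans. In ring-forming economy it is the better of the two (one step against cyclopropanation plus opening), and A3 can be assembled convergently at C8.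
- Against it here:
  - A3 needs the C3/C4 quaternary pair built on an open chain, with a vinyl and a styryl group to be distinguished on C3.
  - The sense of conrotation must be dictated by the C4 stereocentre, whose substituents differ little in size.
  - The C6 terminus is part of a 1,3-diene, which opens other cationic paths, and a Lewis acid sits uneasily with a styrene.
  - The metathesis must choose vinyl over styryl and make a trisubstituted alkene next to a quaternary carbon.
  - The final hydrolysis of a neopentyl methyl ester by acyl substitution is difficult, whereas the tert-butyl ester of the chosen route leaves by alkyl–oxygen cleavage.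
- Comparison: on structure the Nazarov step sets C5 and C6 in the ring-forming event, while the chosen plan sets them earlier on a rigid bicycle and the closure only inherits them; this is less elegant but more predictable. On mechanism the torquoselectivity from an acyclic quaternary centre is a weak point with no counterpart in the chosen plan. On step economy the two are equal after the key step (two steps each); the difference lies in the cost of A3.

Alternative 3: Pauson–Khand bicyclisation. The cut is C5–C6, C7–C8 and C8–C9. In the forward step Co2(CO)8 complexes the methyl alkyne on C4 of the acyclic enyne A6 and combines it with the (E)-C6=C7 alkene and CO in a [2+2+1] cycloaddition. This closes ring A through C5–C6 and ring B through C7–C8 and C8–C9, giving the bicyclic enone A5; conjugate reduction of C5=C9 and ester cleavage would follow by way of A4.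
- In its favour: in bonds and rings per step it is the best of the four (three C–C bonds, both rings, the carbonyl carbon from CO) and clearly better than the chosen step. The E geometry is copied into the trans C6/C7 relationship.
- Against it here:
  - A6 again demands the acyclic quaternary pair.
  - The alkene is 1,2-disubstituted, part of a conjugated diene, and tethered so as to close a six-membered ring; each feature lowers reactivity and invites other modes.
  - The face of C6=C7 is chosen only by remote quaternary centres.
  - The tetrasubstituted C5=C9 enone must afterwards be reduced to the trans junction next to C4 without touching the styrene, at a centre (C5) that cannot be corrected by epimerisation.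
- Comparison: on structure its convergence on the bicycle is unmatched, but the stereochemical burden moves to C5 after ring closure, whereas the chosen plan fixes C5 on ring A before ring B exists. On mechanism cobalt-mediated cyclocarbonylation is dependable for terminal or strained alkenes and much less so for this one, while the titanium exchange needs exactly the terminal vinyl group that 22 offers. On step economy it is equal after the key step (two steps each), better in the key step itself, and worse on the way to the precursor.

Key step: step 12

Remark (assumption): the sense of induction of the C2-symmetric amine is taken from the usual model for such dienes (anhydride endo, dienophile on the face away from the phenyl group on the pyrrolidine carbon beside C5–H); this calls for the (2S,5S) amine, and the (2R,5R) amine would be used if the sense were the opposite.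

Remark (correction): the bicyclo[3.1.0]hexan-1-ol unit of 23 can only be cis-fused at C8–C9; the trans relationship belongs to the ring A/ring B junction C5–C6, and the SMILES of 22 and 23 are consistent with the target at every shared centre.

## Route

Step 1
Reactants: 1 hex-3-yne
Product: 3 diethylmaleic anhydride (3,4-diethylfuran-2,5-dione), via diethylmaleic acid 2 (not isolated)
Conditions: Ni(acac)2(bpy) (10 mol %), Zn powder, MgBr2, 4 Å MS, CO2 (1 atm), DMF, rt; then aq HCl
Reagents that add atoms: carbon dioxide, O=C=O
Why: Nickel-catalysed reductive double carboxylation of an internal alkyne: zerovalent nickel couples alkyne and CO2 to an oxanickelacyclopentenone, zinc reduction and a second CO2 insertion give the cis-dicarboxylate, and the dialkylmaleic acid 2 released on acidification dehydrates spontaneously to the anhydride.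

Step 2
Reactants: 4 (E)-4-methoxybut-3-en-2-one; 5 (2S,5S)-2,5-diphenylpyrrolidine
Product: 6 (E)-4-[(2S,5S)-2,5-diphenylpyrrolidin-1-yl]but-3-en-2-one
Conditions: THF, 60 °C
Reagents that add atoms: none
Why: Conjugate addition–elimination of the secondary amine on the β-methoxy enone (vinylogous transamidation) gives the push–pull E enaminone; no stereocentre is touched.

Step 3
Reactants: 6 (E)-4-[(2S,5S)-2,5-diphenylpyrrolidin-1-yl]but-3-en-2-one
Product: 8 (2S,5S)-1-[(1E)-3-(tert-butyldimethylsilyloxy)buta-1,3-dien-1-yl]-2,5-diphenylpyrrolidine, via potassium dienolate 7 (not isolated)
Conditions: KN(SiMe3)2, THF, −78 °C; then TBSCl, −78 °C → rt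
Reagents that add atoms: tert-butyldimethylsilyl chloride, CC(C)(C)[Si](C)(C)Cl
Why: Kinetic deprotonation of the methyl ketone of the vinylogous amide and O-silylation of the cross-conjugated enolate is the standard entry to 1-amino-3-siloxybutadienes.

Step 4
Reactants: 8 (2S,5S)-1-[(1E)-3-(tert-butyldimethylsilyloxy)buta-1,3-dien-1-yl]-2,5-diphenylpyrrolidine; 3 diethylmaleic anhydride
Product: 10 ring A enone anhydride (3aR,7aS)-3a,7a-diethyl-3a,4-dihydro-2-benzofuran-1,3,5(7aH)-trione, via cycloadduct 9 (not isolated)
Conditions: toluene, rt → 60 °C; then HF (aq), MeCN, 0 °C
Reagents that add atoms: none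
Why: Normal-demand Diels–Alder reaction of the very electron-rich diene with the cyclic anhydride forms C2–C3 and C4–C5, setting C3 and C4 cis from the dienophile geometry and absolute from the auxiliary (anhydride endo, dienophile anti to the shielding phenyl group). HF then cleaves the silyl enol ether and the β-amino ketone loses the amine (E1cB) to give the C5=C6 enone, while the tetraalkylsuccinic anhydride should resist hydrolysis through the gem-dialkyl effect.

Step 5
Reactants: 10 ring A enone anhydride; 11 vinylmagnesium bromide; 12 methyl bromoacetate
Product: 14 ring A keto ester anhydride (C1 ketone; 5α-vinyl; 6β-CH2CO2Me), via bromomagnesium enolate 13 (not isolated)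
Conditions: 11 (2 equiv), CuBr·SMe2 (1 equiv), THF, −78 °C; then 12, DMPU, −78 → −20 °C
Reagents that add atoms: none
Why: Conjugate addition of the divinylcuprate to C5 from the convex α face of the cis-fused bicycle (anti to the anhydride ring), then alkylation of the regiodefined C1–C6 enolate anti to the new vinyl group, sets C5 and C6 trans. C6 is α to the ketone, so the trans arrangement is also the thermodynamic one.

Step 6
Reactants: 14 ring A keto ester anhydride
Product: 16 C1 enol triflate (C1=C2), via potassium enolate 15 (not isolated)
Conditions: KN(SiMe3)2, THF, −78 °C; then PhNTf2, −78 → 0 °C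
Reagents that add atoms: N-phenylbis(trifluoromethanesulfonimide), O=S(=O)(N(c1ccccc1)S(=O)(=O)C(F)(F)F)C(F)(F)F
Why: Kinetic enolisation of the ketone at the C2 methylene (faster than at the C6 methine and far faster than ester enolisation) and O-sulfonylation gives the C1=C2 enol triflate; the C2 enolate cannot reach an anhydride carbonyl for geometric reasons.

Step 7
Reactants: 16 C1 enol triflate
Product: 17 1-ethyl ring A alkene anhydride
Conditions: Et2Zn, Pd(dppf)Cl2 (5 mol %), THF, 50 °C
Reagents that add atoms: diethylzinc, CC[Zn]CC
Why: Negishi coupling of the alkenyl triflate; the wide-bite-angle dppf ligand favours reductive elimination over β-hydride elimination of the ethylpalladium intermediate, and diethylzinc should leave the ester and the hindered anhydride untouched.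

Step 8
Reactants: 17 1-ethyl ring A alkene anhydride
Product: 18 hydroxy lactone (lactol carbon on C3; lactone carbonyl on C4)
Conditions: LiAlH(OtBu)3, THF, −40 → 0 °C; then aq HCl
Reagents that add atoms: none
Why: Partial reduction of a cyclic anhydride to the γ-hydroxy lactone (pseudo-acid) by a bulky alkoxyaluminium hydride, which should not reduce the methyl ester. Attack is expected at the C3 carbonyl, flanked only by the sp2 C2–H, and not at the C4 carbonyl, which is screened by C5 and the cis C6 side chain.

Step 9
Reactants: 18 hydroxy lactone
Product: 19 styryl acid (3β-(E)-styryl; 4β-CO2H)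
Conditions: (EtO)2P(O)CH2Ph, NaH, THF, 0 °C → rt; then aq HCl
Reagents that add atoms: diethyl benzylphosphonate, CCOP(=O)(Cc1ccccc1)OCC
Why: Horner–Wadsworth–Emmons olefination of the aldehyde carboxylate that base unmasks from the pseudo-acid. The semi-stabilised benzylphosphonate anion gives the E styrene, a preference reinforced by the quaternary C3, and is too weak a base to enolise the methyl ester appreciably.

Step 10
Reactants: 19 styryl acid
Product: 20 styryl tert-butyl ester
Conditions: Cl3CC(=NH)OtBu, CH2Cl2/cyclohexane, rt
Reagents that add atoms: tert-butyl 2,2,2-trichloroacetimidate, CC(C)(C)OC(=N)C(Cl)(Cl)Cl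
Why: tert-Butylation at the carboxylate oxygen by the acid-activated imidate (an SN1-type O-alkylation) is insensitive to the neopentyl hindrance that would defeat esterification by acyl substitution.

Step 11
Reactants: 20 styryl tert-butyl ester
Product: 22 Kulinkovich precursor (methyl 2-substituted butanoate on C6; vinyl on C5), via lithium enolate 21 (not isolated)
Conditions: LiN(iPr)2, THF, −78 °C; then EtI, DMPU, −78 → −30 °C
Reagents that add atoms: iodoethane, CCI
Why: Alkylation of the only enolisable ester (the tert-butyl ester has no α-hydrogen). With C6–H eclipsing the enolate plane (allylic 1,3-strain), iodoethane should approach anti to the bulkier C5 branch, which gives the C7 configuration shown; any C7 epimer converges in step 13.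

Step 12
Reactants: 22 Kulinkovich precursor
Product: 23 cyclopropanol (bicyclo[3.1.0]hexan-1-ol spanning C8, C9 and the future methyl carbon)
Conditions: Ti(OiPr)4 (1.5 equiv), c-C5H9MgCl (4.5 equiv, slow addition), THF, rt; then aq NH4Cl
Reagents that add atoms: none
Why: Intramolecular Kulinkovich cyclopropanation: Ti(OiPr)4 and two equivalents of c-C5H9MgCl give a dicyclopentyltitanium species that loses cyclopentane to form a cyclopentene–titanium complex (a titanacyclopropane, formally divalent titanium), and the weakly bound 1,2-disubstituted cyclopentene is displaced by the terminal C5 vinyl group. The new titanacyclopropane inserts the C8 ester carbonyl into its Ti–C9 bond, forming C8–C9 and closing ring B in a 5-exo-trig sense; loss of methoxide gives a β-titanio ketone whose Ti–CH2 bond adds to the C8 carbonyl (3-exo-trig) to close the cyclopropane. The closest known reaction type is the conversion of hex-5-enoates into bicyclo[3.1.0]hexan-1-ols with the same reagents. The ring A/ring B junction is trans because the C5 vinyl (α) and the C6 side chain (β) are already trans and neither centre is touched. The cyclopropane can only be cis-fused to ring B, so C8 follows C9, and C9 is set by the vinyl face that carries titanium: the Ti–CH2 unit should lie away from the quaternary C4, placing the cyclopropane CH2 on the β face, and this centre is provisional because step 13 equilibrates C9. Alkene selectivity rests on ligand exchange being limited to monosubstituted alkenes, so the trisubstituted C1=C2 and the 1,2-disubstituted styrene stay uncoordinated; ester selectivity rests on the tert-butyl ester sitting on a quaternary carbon while the methyl ester is delivered intramolecularly. Slow addition of the hindered secondary Grignard reagent should keep direct addition to the methyl ester slower than the titanium-mediated cyclisation.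

Step 13
Reactants: 23 cyclopropanol
Product: 24 isospiculoic acid A tert-butyl ester
Conditions: KOtBu (20 mol %), tBuOH/THF, rt
Reagents that add atoms: none
Why: Base-induced strain-release opening of the cyclopropanolate toward the less substituted carbon (primary homoenolate, protonated by tBuOH) unmasks the C8 ketone and turns the cyclopropane CH2 into the C9 methyl. The same alkoxide equilibrates the α-centres C7 and C9 to the all-trans 2,5-dialkylcyclopentanone.

Step 14
Reactants: 24 isospiculoic acid A tert-butyl ester
Product: 25 isospiculoic acid A
Conditions: CF3CO2H, CH2Cl2, 0 °C
Reagents that add atoms: none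
Why: Acidolysis of the tert-butyl ester by alkyl–oxygen cleavage (AAL1, loss of isobutene) needs no nucleophile at the hindered carbonyl and no base, so C7 and C9 are not disturbed; low temperature and short contact should spare the two alkenes.

## Compound list

1 | hex-3-yne | CCC#CCC | starting material
2 | (Z)-2,3-diethylbut-2-enedioic acid (diethylmaleic acid) | CC/C(C(=O)O)=C(\CC)C(=O)O | intermediate (not isolated)
3 | 3,4-diethylfuran-2,5-dione (diethylmaleic anhydride) | CCC1=C(CC)C(=O)OC1=O | intermediate
4 | (E)-4-methoxybut-3-en-2-one | CO/C=C/C(C)=O | starting material
5 | (2S,5S)-2,5-diphenylpyrrolidine | N1[C@H](c2ccccc2)CC[C@H]1c1ccccc1 | starting material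
6 | (E)-4-[(2S,5S)-2,5-diphenylpyrrolidin-1-yl]but-3-en-2-one | CC(=O)/C=C/N1[C@H](c2ccccc2)CC[C@H]1c1ccccc1 | intermediate
7 | potassium dienolate of 6 (cross-conjugated enolate, E enamine) | [K+].[O-]C(=C)/C=C/N1[C@H](c2ccccc2)CC[C@H]1c1ccccc1 | intermediate (not isolated)
8 | (2S,5S)-1-[(1E)-3-(tert-butyldimethylsilyloxy)buta-1,3-dien-1-yl]-2,5-diphenylpyrrolidine | C=C(O[Si](C)(C)C(C)(C)C)/C=C/N1[C@H](c2ccccc2)CC[C@H]1c1ccccc1 | intermediate
9 | Diels–Alder cycloadduct: C1=C6 silyl enol ether, pyrrolidinyl group on C5 (β, cis to the anhydride), cis-fused anhydride on C3/C4 with both ethyls α | CC(C)(C)[Si](C)(C)OC1=C[C@H](N2[C@H](c3ccccc3)CC[C@H]2c4ccccc4)[C@]5(CC)C(=O)OC(=O)[C@]5(CC)C1 | intermediate (not isolated)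
10 | (3aR,7aS)-3a,7a-diethyl-3a,4-dihydro-2-benzofuran-1,3,5(7aH)-trione: ring A enone (C1 ketone, C5=C6) with the cis anhydride on C3/C4 | O=C1C[C@@]2(CC)C(=O)OC(=O)[C@@]2(CC)C=C1 | intermediate
11 | vinylmagnesium bromide | C=C[Mg]Br | starting material
12 | methyl bromoacetate | COC(=O)CBr | starting material
13 | bromomagnesium C1–C6 enolate of the 5α-vinyl adduct | Br[Mg]OC1=C[C@@H](C=C)[C@]2(CC)C(=O)OC(=O)[C@]2(CC)C1 | intermediate (not isolated)
14 | ring A keto ester anhydride: C1 ketone, 5α-vinyl, 6β-(2-methoxy-2-oxoethyl), cis anhydride on C3/C4 (carbonyls β, ethyls α) | O=C1C[C@@]2(CC)C(=O)OC(=O)[C@@]2(CC)[C@H](C=C)[C@H]1CC(=O)OC | intermediate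
15 | potassium C1–C2 enolate of 14 | [K+].[O-]C1=C[C@@]2(CC)C(=O)OC(=O)[C@@]2(CC)[C@H](C=C)[C@H]1CC(=O)OC | intermediate (not isolated)
16 | C1 enol triflate (C1=C2) of 14 | O=S(=O)(OC1=C[C@@]2(CC)C(=O)OC(=O)[C@@]2(CC)[C@H](C=C)[C@H]1CC(=O)OC)C(F)(F)F | intermediate
17 | 1-ethyl ring A alkene anhydride: C1(Et)=C2, 5α-vinyl, 6β-CH2CO2Me, cis anhydride on C3/C4 | CCC1=C[C@@]2(CC)C(=O)OC(=O)[C@@]2(CC)[C@H](C=C)[C@H]1CC(=O)OC | intermediate
18 | hydroxy lactone (pseudo-acid): lactol carbon on C3, lactone carbonyl on C4, both β; lactol epimers in equilibrium with the open aldehyde acid | CCC1=C[C@@]2(CC)C(O)OC(=O)[C@@]2(CC)[C@H](C=C)[C@H]1CC(=O)OC | intermediate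
19 | styryl acid: 3β-(E)-styryl, 4β-CO2H, 3α,4α-diethyl, 5α-vinyl, 6β-CH2CO2Me, C1(Et)=C2 | CCC1=C[C@](/C=C/c2ccccc2)(CC)[C@@](CC)(C(=O)O)[C@H](C=C)[C@H]1CC(=O)OC | intermediate
20 | tert-butyl ester of 19 | CCC1=C[C@](/C=C/c2ccccc2)(CC)[C@@](CC)(C(=O)OC(C)(C)C)[C@H](C=C)[C@H]1CC(=O)OC | intermediate
21 | lithium enolate of the methyl ester of 20 (OMe cis to C6) | CCC1=C[C@](/C=C/c2ccccc2)(CC)[C@@](CC)(C(=O)OC(C)(C)C)[C@H](C=C)[C@H]1/C=C(\OC)O[Li] | intermediate (not isolated)
22 | Kulinkovich precursor: ring A tert-butyl ester with 5α-vinyl and, on C6 (β), the methyl butanoate arm CH(Et)CO2Me (C7 as in the target) | CCC1=C[C@](/C=C/c2ccccc2)(CC)[C@@](CC)(C(=O)OC(C)(C)C)[C@H](C=C)[C@H]1[C@@H](CC)C(=O)OC | intermediate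
23 | cyclopropanol: ring B closed through C8–C9 and trans-fused to ring A at C5–C6; cis-fused cyclopropane on C8–C9 with its CH2 β, C8–OH and C9–H α | CCC1=C[C@](/C=C/c2ccccc2)(CC)[C@@](CC)(C(=O)OC(C)(C)C)[C@H]2[C@H]1[C@@H](CC)[C@]3(O)C[C@H]23 | intermediate
24 | isospiculoic acid A tert-butyl ester (all-trans ring B ketone: 7α-ethyl, 9β-methyl) | CCC1=C[C@](/C=C/c2ccccc2)(CC)[C@@](CC)(C(=O)OC(C)(C)C)[C@H]2[C@H]1[C@@H](CC)C(=O)[C@@H]2C | intermediate
25 | isospiculoic acid A | CCC1=C[C@](/C=C/c2ccccc2)(CC)[C@@](CC)(C(=O)O)[C@H]2[C@H]1[C@@H](CC)C(=O)[C@@H]2C | target

## Step count and least certain steps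

Total step count: 14. Longest linear sequence: 13 steps (steps 2 to 14, from 4 to 25); step 1 is a one-step branch.

Step 12 (key step). The most likely failure is that ligand exchange onto the vinyl group does not occur, because that group sits on C5 beside the quaternary C4 and the ester is α-branched; the cyclopentene–titanium complex would then decay or add to the methyl ester intermolecularly. Fallback: from 22, the methyl ester alone is saponified (LiOH, aqueous THF; the tert-butyl ester on the quaternary C4 is expected to survive) to the C8 carboxylic acid F1, which (PhSe)2/Bu3P converts into the Se-phenyl selenoester F2. Bu3SnH and AIBN in hot benzene then generate the C8 acyl radical, which closes ring B by 5-exo-trig addition to the inner carbon of the C5 vinyl group (the same C8–C9 bond); the primary radical left on the terminal carbon is reduced to the C9 methyl. Brief KOtBu/tBuOH treatment as in step 13 settles C7 and C9, and the route is rejoined at 24.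

Step 4. The most likely failure is a sluggish cycloaddition, because both reacting carbons of the dienophile are fully substituted and the diene carries a bulky auxiliary; facial selectivity would erode at the temperature then required. Fallback: from 3, the cycloaddition is run with the smaller, achiral and more reactive (E)-1-(dimethylamino)-3-(tert-butyldimethylsilyloxy)buta-1,3-diene F3. The racemic dimethylamino cycloadduct F4 is treated with HF as in step 4, and the racemic enone anhydride is resolved by preparative chromatography on a chiral stationary phase, which removes the mirror-image enone anhydride F5 and rejoins the route at 10.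

Step 5. The most likely failure is slow C-alkylation of the hindered magnesium enolate, which would allow proton transfer between enolate and product (loss of regiocontrol, unalkylated ketone) or attack of the organometallic species on the anhydride. Fallback: from 10, the conjugate addition is run with Me3SiCl present at −78 °C so that the enolate is silylated as it forms, and the trimethylsilyl enol ether F6 is isolated. Anhydrous fluoride (Bu4N[Ph3SiF2]) then liberates the ammonium enolate in the presence of 12, and C-alkylation rejoins the route at 14.

Step 8. The most likely failure is hydride delivery to the C4 carbonyl instead of the C3 carbonyl, or further reduction of the ring-opened aldehyde to the lactone, because the steric difference between the two carbonyls is modest and the aluminate intermediate can collapse before work-up. Fallback: from 17, the anhydride is opened with LiSEt, a larger nucleophile that cannot over-react, at the less hindered C3 carbonyl to give the S-ethyl thioester acid F7. tert-Butylation as in step 10 gives the thioester tert-butyl ester F8, Fukuyama reduction (Et3SiH, Pd/C) gives the C3 aldehyde F9, and the olefination of step 9 then delivers 20 directly, where the route is rejoined.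

## Further compounds

F1 | step 12 | C8 carboxylic acid from 22 (tert-butyl ester retained) | CCC1=C[C@](/C=C/c2ccccc2)(CC)[C@@](CC)(C(=O)OC(C)(C)C)[C@H](C=C)[C@H]1[C@@H](CC)C(=O)O
F2 | step 12 | Se-phenyl selenoester of F1 | CCC1=C[C@](/C=C/c2ccccc2)(CC)[C@@](CC)(C(=O)OC(C)(C)C)[C@H](C=C)[C@H]1[C@@H](CC)C(=O)[Se]c1ccccc1
F3 | step 4 | (E)-1-(dimethylamino)-3-(tert-butyldimethylsilyloxy)buta-1,3-diene | C=C(O[Si](C)(C)C(C)(C)C)/C=C/N(C)C
F4 | step 4 | racemic dimethylamino cycloadduct (one enantiomer drawn) | CC(C)(C)[Si](C)(C)OC1=C[C@H](N(C)C)[C@]2(CC)C(=O)OC(=O)[C@]2(CC)C1
F5 | step 4 | (3aS,7aR)-3a,7a-diethyl-3a,4-dihydro-2-benzofuran-1,3,5(7aH)-trione, mirror image of 10 | O=C1C[C@]2(CC)C(=O)OC(=O)[C@]2(CC)C=C1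
F6 | step 5 | trimethylsilyl enol ether (C1=C6) of the 5α-vinyl adduct | C[Si](C)(C)OC1=C[C@@H](C=C)[C@]2(CC)C(=O)OC(=O)[C@]2(CC)C1
F7 | step 8 | S-ethyl thioester (on C3) carboxylic acid (on C4) | CCC1=C[C@](C(=O)SCC)(CC)[C@@](CC)(C(=O)O)[C@H](C=C)[C@H]1CC(=O)OC
F8 | step 8 | tert-butyl ester of F7 | CCC1=C[C@](C(=O)SCC)(CC)[C@@](CC)(C(=O)OC(C)(C)C)[C@H](C=C)[C@H]1CC(=O)OC
F9 | step 8 | C3 aldehyde tert-butyl ester | CCC1=C[C@](C=O)(CC)[C@@](CC)(C(=O)OC(C)(C)C)[C@H](C=C)[C@H]1CC(=O)OC
A1 | alternative 1 | cis-diethyl ring A enone anhydride (identical with 10) | O=C1C[C@@]2(CC)C(=O)OC(=O)[C@@]2(CC)C=C1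
A2 | alternative 2 | all-trans ring B cyclopentanone with C1 methylidene and C3 vinyl arms | C=C(CC)[C@@H]1[C@@H](CC)C(=O)[C@H](C)[C@H]1[C@](CC)(C(=O)OC)[C@@](CC)(C=C)/C=C/c1ccccc1
A3 | alternative 2 | (E,E)-dienone precursor of the Nazarov cyclisation | C=C(CC)/C=C(\CC)C(=O)/C(C)=C/[C@](CC)(C(=O)OC)[C@@](CC)(C=C)/C=C/c1ccccc1
A4 | alternative 2 | isospiculoic acid A methyl ester | CCC1=C[C@](/C=C/c2ccccc2)(CC)[C@@](CC)(C(=O)OC)[C@H]2[C@H]1[C@@H](CC)C(=O)[C@@H]2C
A5 | alternative 3 | bicyclic C5=C9 enone methyl ester | CCC1=C[C@](/C=C/c2ccccc2)(CC)[C@@](CC)(C(=O)OC)C2=C(C)C(=O)[C@H](CC)[C@@H]12
A6 | alternative 3 | acyclic bis-quaternary enyne precursor | CC/C=C/C(CC)=C\[C@](/C=C/c1ccccc1)(CC)[C@@](CC)(C(=O)OC)C#CC
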